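A direct plan would keep ring B from methyl 3,5-dihydroxybenzoate A1 and turn it in about ten steps into the racemic ynol ether A2,
a 1-methoxyalkyne on a silylated ring B carbinol; ring A would then be grown on A2 by heating with 3-methylcyclobutenone A3
(ketene (2+2) addition, ring opening, 6π closure) to phenol A4; bromination, desilylation to diol A5, a twofold oxidation and acetal cleavage would follow.
Its weakest steps would be (a) the run-up to A2: the formyl carbon would be put in, reduced to lactone and lactol and oxidised back much later,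
so that ten steps would add protecting groups and one prenyl group but no new ring;
(b) the benzannulation: a crowded, acid-labile ynol ether would have to trap a volatile ketene at 80–110 °C in one orientation, on ten-step material;
(c) the twofold oxidation of A5: any half-oxidised material would drain to lactol and lactone on the most precious intermediate.

Plan of the new route
Cuts: in ring B the bonds B-C1–B-C2, B-C1–B-C6 and B-C3–B-C4; ring A is bought (3,5-dimethoxytoluene) and ring B is made last, in one operation.
Enabling feature: the hydroxyl on A-C5 is ortho to the ketone, so ring A, the carbonyl carbon and B-C1 can be carried as a benzofuran-3(2H)-one whose O1–C2 bond is a leaving group on the future B-C1.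
Condensing its C2 with diethyl ketomalonate joins two carbons of like (nucleophilic) polarity and turns B-C1 into the electrophilic end of an aryloxy-alkylidene malonate.
A regiodefined enolate of 6-methylhept-5-en-2-one then adds there, the furanone opens to free the ring A phenol, and a Claisen closure gives the hexasubstituted resorcinol ring with prenyl and ester in place.
There is no ynol ether and no benzannulation of ring A; the ketone never leaves the ketone level, so only one ester is adjusted and the benzylic alcohol rests as a hemiketal without carbinol hydrogen; bromine enters on a small phenol.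

Key step: step 6

Remark: locants used below are A-C1 (OMe), A-C3 (Me), A-C4 (Br), A-C5 (OH), A-C6 (carries C=O), B-C1 (carries C=O), B-C2 (CHO), B-C3 and B-C5 (OH), B-C6 (prenyl); the target has no stereocentre and no alkene geometry to set.

Step 1
Reactants: 1 3,5-dimethoxytoluene; 2 2-chloro-N-methoxy-N-methylacetamide
Product: 4 2-chloro-1-(2,6-dimethoxy-4-methylphenyl)ethan-1-one, via aryllithium 3 (not isolated)
Conditions: n-BuLi (1.1 equiv), THF, 0 °C → rt; then 2, −78 → 0 °C; 1 M HCl
Reagents that add atoms: none
Why: Directed ortho-lithiation puts lithium between the two methoxy groups, and acylation of aryllithium 3 with the Weinreb amide should stop at the ketone because the chelated tetrahedral adduct survives until the acid quench.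

Step 2
Reactants: 4 2-chloro-1-(2,6-dimethoxy-4-methylphenyl)ethan-1-one
Product: 5 2-chloro-1-(2-hydroxy-6-methoxy-4-methylphenyl)ethan-1-one
Conditions: BCl3 (1.2 equiv), CH2Cl2, −78 → 0 °C; H2O
Reagents that add atoms: none
Why: Chelation-controlled ether cleavage by BCl3, bound to the ketone oxygen, should remove only one of the two equivalent ortho-methoxy groups, since the boron phenoxide chelate that forms resists a second cleavage.

Step 3
Reactants: 5 2-chloro-1-(2-hydroxy-6-methoxy-4-methylphenyl)ethan-1-one
Product: 7 7-bromo-4-methoxy-6-methylbenzofuran-3(2H)-one, via bromophenol 6 (not isolated)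
Conditions: NBS (1.0 equiv), i-Pr2NH (0.1 equiv), CH2Cl2, −78 → 0 °C, dark; then solvent exchange, NaOAc (3 equiv), EtOH, 78 °C
Reagents that add atoms: N-bromosuccinimide, O=C1CCC(=O)N1Br
Why: Amine-mediated ortho-bromination of a phenol (N-bromoamine held by the hydroxyl) should put bromine on the only free ortho carbon A-C4, and acetate then induces intramolecular O-alkylation (5-exo-tet Williamson closure) of the 2-hydroxyphenacyl chloride to the furanone.

Step 4
Reactants: 7 7-bromo-4-methoxy-6-methylbenzofuran-3(2H)-one; 8 diethyl ketomalonate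
Product: 10 diethyl 2-(7-bromo-4-methoxy-6-methyl-3-oxobenzofuran-2(3H)-ylidene)propanedioate, via aldol adduct 9 (not isolated)
Conditions: TiCl4 (2 equiv), pyridine (4 equiv), THF, 0 °C → rt
Reagents that add atoms: none
Why: Knoevenagel-type condensation: the titanium enolate of 7 adds to the strongly electrophilic central carbonyl of 8, and aldol 9 loses water by E1cB, because C2–H is still α to the ketone, to give the tetrasubstituted push–pull alkene.

Step 5
Reactants: 11 methyl vinyl ketone; 12 (2-methylprop-1-en-1-yl)magnesium bromide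
Product: 13 trimethyl[(6-methylhepta-2,5-dien-2-yl)oxy]silane (E/Z mixture)
Conditions: CuBr·SMe2 (5 mol %), Me3SiCl (2 equiv), THF, −78 °C; Et3N, pentane, cold aq. NaHCO3; distillation
Reagents that add atoms: chlorotrimethylsilane, C[Si](C)(C)Cl
Why: Copper-catalysed conjugate addition of an alkenyl Grignard reagent to an enone with in situ silylation traps the enolate where it forms, which fixes the enol double bond between C2 and C3 of the future 6-methylhept-5-en-2-one unit, a regiochemistry that deprotonation of the ketone would not give cleanly.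

Step 6
Reactants: 10 diethyl 2-(7-bromo-4-methoxy-6-methyl-3-oxobenzofuran-2(3H)-ylidene)propanedioate; 13 trimethyl[(6-methylhepta-2,5-dien-2-yl)oxy]silane
Product: 18 ethyl 2-(3-bromo-2-hydroxy-6-methoxy-4-methylbenzoyl)-4,6-dihydroxy-3-(3-methylbut-2-en-1-yl)benzoate, via lithium enolate 14 (not isolated), via Michael adduct 15 (not isolated), via ring-opened ylidene malonate 16 (not isolated), via cyclohexenedione 17 (not isolated)
Conditions: 13 (1.3 equiv), MeLi (1.25 equiv), THF, 0 °C → rt; add 10, −78 → 0 °C; then NaOEt (4 equiv), EtOH, 0 → 70 °C; 1 M HCl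
Reagents that add atoms: none
Why: Proposed new method: MeLi cleaves 13 to the regiodefined lithium enolate 14, whose C3 should add to C2 of 10 (the carbon that carries the ring oxygen and is β to both esters) to give malonate anion 15, which expels the ring A aryloxide by E1cB and so opens the furanone to 16; under NaOEt the methyl ketone enolate of 16 attacks the ester cis to it (Claisen condensation, 6-exo-trig at the ester carbonyl, closing ring B through the B-C3 to B-C4 bond) and dione 17 tautomerises to the resorcinol. The closest known reaction types are the addition–elimination of enolates to alkoxymethylene malonates, the Michael–retro-Michael–aldol ring transformation of 3-formylchromones into 2-hydroxybenzophenones, and the Michael–Claisen (dimedone-type) synthesis of resorcylates. The stereocentres of 15 to 17 are transient and end as sp2 carbons, so nothing has to be controlled. Three selectivities are needed: the ketone must react first through its internal α-carbon, which the preformed enolate secures; attack must go to C2 and not to the malonate carbon or a carbonyl group, which the push–pull polarisation by O1 and two esters favours and the irreversible loss of aryloxide funnels; and the last enolate must acylate on the ester and not add to the diaryl ketone, which is shielded by four ortho groups and deactivated as the ortho-phenoxide. Aromatisation of ring B makes the sequence irreversible and should also return any O-acylated pyranone to the productive path.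

Step 7
Reactants: 18 ethyl 2-(3-bromo-2-hydroxy-6-methoxy-4-methylbenzoyl)-4,6-dihydroxy-3-(3-methylbut-2-en-1-yl)benzoate
Product: 19 ethyl 2-(3-bromo-2-hydroxy-6-methoxy-4-methylbenzoyl)-4,6-bis(tert-butyldimethylsilyloxy)-3-(3-methylbut-2-en-1-yl)benzoate
Conditions: TBSCl (2.4 equiv), imidazole (5 equiv), DMF, 0 °C → rt
Reagents that add atoms: tert-butyldimethylsilyl chloride, CC(C)(C)[Si](C)(C)Cl
Why: Imidazole-promoted silylation should take the two ring B phenols and leave the ring A hydroxyl, which is flanked by bromine and the acyl group and hydrogen-bonded to the ketone; capping ring B removes the phenoxide donation that would deactivate the ester toward hydride.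

Step 8
Reactants: 19 ethyl 2-(3-bromo-2-hydroxy-6-methoxy-4-methylbenzoyl)-4,6-bis(tert-butyldimethylsilyloxy)-3-(3-methylbut-2-en-1-yl)benzoate
Product: 20 (3-bromo-2-hydroxy-6-methoxy-4-methylphenyl)[3,5-bis(tert-butyldimethylsilyloxy)-2-(hydroxymethyl)-6-(3-methylbut-2-en-1-yl)phenyl]methanone
Conditions: i-Bu2AlH (3.5 equiv), CH2Cl2, −78 → −20 °C; aq. potassium sodium tartrate
Reagents that add atoms: none
Why: Ester reduction with i-Bu2AlH; the diaryl ketone is flanked by four ortho substituents and held in an aluminium phenoxide chelate of the A-C5 hydroxyl, so that, like other tetra-ortho-substituted benzophenones, it should resist hydride at low temperature, and the alcohol formed rests as its cyclic hemiketal.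

Step 9
Reactants: 20 (3-bromo-2-hydroxy-6-methoxy-4-methylphenyl)[3,5-bis(tert-butyldimethylsilyloxy)-2-(hydroxymethyl)-6-(3-methylbut-2-en-1-yl)phenyl]methanone
Product: 21 2-(3-bromo-2-hydroxy-6-methoxy-4-methylbenzoyl)-4,6-bis(tert-butyldimethylsilyloxy)-3-(3-methylbut-2-en-1-yl)benzaldehyde
Conditions: MnO2 (activated, 20 equiv), CH2Cl2, rt
Reagents that add atoms: none
Why: Benzylic alcohol oxidation with MnO2; the hemiketal form of 20 has no carbinol hydrogen and cannot go on to a lactone, so that only the open hydroxy ketone is oxidised and the aldehyde level is reached without touching the ketone.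

Step 10
Reactants: 21 2-(3-bromo-2-hydroxy-6-methoxy-4-methylbenzoyl)-4,6-bis(tert-butyldimethylsilyloxy)-3-(3-methylbut-2-en-1-yl)benzaldehyde
Product: 22 Pestalone B, 2-(3-bromo-2-hydroxy-6-methoxy-4-methylbenzoyl)-4,6-dihydroxy-3-(3-methylbut-2-en-1-yl)benzaldehyde
Conditions: HF·pyridine, pyridine, THF, 0 °C → rt
Reagents that add atoms: none
Why: Fluoride-induced cleavage of the aryl silyl ethers, driven by the Si–F bond, under buffered weakly acidic conditions that should spare the ortho-prenylphenol from chroman formation and avoid the base-induced Cannizzaro–Tishchenko shift of the keto aldehyde.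

Compound list
1 | 3,5-dimethoxytoluene | COc1cc(C)cc(OC)c1 | starting material
2 | 2-chloro-N-methoxy-N-methylacetamide | CON(C)C(=O)CCl | starting material
3 | (2,6-dimethoxy-4-methylphenyl)lithium | [Li]c1c(OC)cc(C)cc1OC | intermediate
4 | 2-chloro-1-(2,6-dimethoxy-4-methylphenyl)ethan-1-one | COc1cc(C)cc(OC)c1C(=O)CCl | intermediate
5 | 2-chloro-1-(2-hydroxy-6-methoxy-4-methylphenyl)ethan-1-one | COc1cc(C)cc(O)c1C(=O)CCl | intermediate
6 | 1-(3-bromo-2-hydroxy-6-methoxy-4-methylphenyl)-2-chloroethan-1-one | COc1cc(C)c(Br)c(O)c1C(=O)CCl | intermediate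
7 | 7-bromo-4-methoxy-6-methylbenzofuran-3(2H)-one | COc1cc(C)c(Br)c2OCC(=O)c12 | intermediate
8 | diethyl ketomalonate (diethyl 2-oxopropanedioate) | CCOC(=O)C(=O)C(=O)OCC | starting material
9 | (±)-diethyl 2-(7-bromo-4-methoxy-6-methyl-3-oxo-2,3-dihydrobenzofuran-2-yl)-2-hydroxypropanedioate | CCOC(=O)C(O)(C(=O)OCC)C1Oc2c(Br)c(C)cc(OC)c2C1=O | intermediate
10 | diethyl 2-(7-bromo-4-methoxy-6-methyl-3-oxobenzofuran-2(3H)-ylidene)propanedioate | CCOC(=O)C(C(=O)OCC)=C1Oc2c(Br)c(C)cc(OC)c2C1=O | intermediate
11 | methyl vinyl ketone (but-3-en-2-one) | CC(=O)C=C | starting material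
12 | (2-methylprop-1-en-1-yl)magnesium bromide | CC(C)=C[Mg]Br | starting material
13 | trimethyl[(6-methylhepta-2,5-dien-2-yl)oxy]silane, E/Z mixture at C2=C3 | CC(O[Si](C)(C)C)=CCC=C(C)C | intermediate
14 | lithium 6-methylhepta-2,5-dien-2-olate | [Li]OC(C)=CCC=C(C)C | intermediate
15 | diethyl 2-[7-bromo-4-methoxy-6-methyl-2-(6-methyl-2-oxohept-5-en-3-yl)-3-oxo-2,3-dihydrobenzofuran-2-yl]propanedioate, racemic diastereomer mixture, present as its lithium malonate | CCOC(=O)C(C(=O)OCC)C1(C(CC=C(C)C)C(C)=O)Oc2c(Br)c(C)cc(OC)c2C1=O | intermediate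
16 | (±)-diethyl 2-[3-acetyl-1-(3-bromo-2-hydroxy-6-methoxy-4-methylphenyl)-6-methyl-1-oxohept-5-en-2-ylidene]propanedioate, present as its phenoxide | CCOC(=O)C(C(=O)OCC)=C(C(=O)c1c(O)c(Br)c(C)cc1OC)C(CC=C(C)C)C(C)=O | intermediate
17 | (±)-ethyl 2-(3-bromo-2-hydroxy-6-methoxy-4-methylbenzoyl)-3-(3-methylbut-2-en-1-yl)-4,6-dioxocyclohex-1-ene-1-carboxylate | CCOC(=O)C1=C(C(=O)c2c(O)c(Br)c(C)cc2OC)C(CC=C(C)C)C(=O)CC1=O | intermediate
18 | ethyl 2-(3-bromo-2-hydroxy-6-methoxy-4-methylbenzoyl)-4,6-dihydroxy-3-(3-methylbut-2-en-1-yl)benzoate | CCOC(=O)c1c(O)cc(O)c(CC=C(C)C)c1C(=O)c1c(O)c(Br)c(C)cc1OC | intermediate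
19 | ethyl 2-(3-bromo-2-hydroxy-6-methoxy-4-methylbenzoyl)-4,6-bis(tert-butyldimethylsilyloxy)-3-(3-methylbut-2-en-1-yl)benzoate | CCOC(=O)c1c(O[Si](C)(C)C(C)(C)C)cc(O[Si](C)(C)C(C)(C)C)c(CC=C(C)C)c1C(=O)c1c(O)c(Br)c(C)cc1OC | intermediate
20 | (3-bromo-2-hydroxy-6-methoxy-4-methylphenyl)[3,5-bis(tert-butyldimethylsilyloxy)-2-(hydroxymethyl)-6-(3-methylbut-2-en-1-yl)phenyl]methanone, in equilibrium with its cyclic hemiketal | OCc1c(O[Si](C)(C)C(C)(C)C)cc(O[Si](C)(C)C(C)(C)C)c(CC=C(C)C)c1C(=O)c1c(O)c(Br)c(C)cc1OC | intermediate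
21 | 2-(3-bromo-2-hydroxy-6-methoxy-4-methylbenzoyl)-4,6-bis(tert-butyldimethylsilyloxy)-3-(3-methylbut-2-en-1-yl)benzaldehyde | O=Cc1c(O[Si](C)(C)C(C)(C)C)cc(O[Si](C)(C)C(C)(C)C)c(CC=C(C)C)c1C(=O)c1c(O)c(Br)c(C)cc1OC | intermediate
22 | Pestalone B | COc1cc(C)c(Br)c(O)c1C(=O)c1c(C=O)c(O)cc(O)c1CC=C(C)C | target

Total step count: 10. Longest linear sequence: 9 (steps 1 to 4 and 6 to 10; step 5 supplies the enol silane).

Steps most likely to fail

Step 6 (Proposed new method). The last Claisen closure may stall, because the methyl ketone has to be enolised in an intermediate that already carries two negative charges; retro-addition would then scramble the enolate regiochemistry, or the chain would rest as an O-acylated pyranone. The fallback uses known reaction types and closes the second ring bond through a stabilised β-keto ester carbon whose regiochemistry is intrinsic. It sets out from 10. The dianion (NaH, then n-BuLi, THF, 0 °C) of allyl 7-methyl-3-oxooct-6-enoate F1, itself made from allyl acetoacetate dianion and prenyl bromide, would add through its γ-carbon to C2 of 10 with loss of the aryloxide. The β-keto ester methylene would then close ring B by Dieckmann condensation on warming, to give 3-allyl 1-ethyl 6-(3-bromo-2-hydroxy-6-methoxy-4-methylbenzoyl)-2,4-dihydroxy-5-(3-methylbut-2-en-1-yl)benzene-1,3-dicarboxylate F2. Pd(PPh3)4 and morpholine would remove the allyl ester (Tsuji–Trost deallylation) to 4-(3-bromo-2-hydroxy-6-methoxy-4-methylbenzoyl)-3-(ethoxycarbonyl)-2,6-dihydroxy-5-(3-methylbut-2-en-1-yl)benzoic acid F3. As a 2,6-dihydroxybenzoic acid, F3 should lose CO2 on gentle warming, and the route is rejoined at 18.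

Step 8. Chemoselectivity may be lost, with hydride delivered to the ketone as well as to the ester, or a silyl group may shift to the new alkoxide. The fallback asks for no selectivity between the two carbonyl groups. It sets out from 18. Full silylation (TBSOTf, 2,6-lutidine) would give ethyl 2-[3-bromo-2-(tert-butyldimethylsilyloxy)-6-methoxy-4-methylbenzoyl]-4,6-bis(tert-butyldimethylsilyloxy)-3-(3-methylbut-2-en-1-yl)benzoate F4. Excess i-Bu2AlH at room temperature would reduce both carbonyl groups to the racemic diol [3-bromo-2-(tert-butyldimethylsilyloxy)-6-methoxy-4-methylphenyl][3,5-bis(tert-butyldimethylsilyloxy)-2-(hydroxymethyl)-6-(3-methylbut-2-en-1-yl)phenyl]methanol F5. Excess Dess–Martin periodinane would oxidise both alcohols at once to 2-[3-bromo-2-(tert-butyldimethylsilyloxy)-6-methoxy-4-methylbenzoyl]-4,6-bis(tert-butyldimethylsilyloxy)-3-(3-methylbut-2-en-1-yl)benzaldehyde F6, and HF·pyridine would then give 22.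

Step 3. Bromine may enter para to the hydroxyl (A-C2) or on the chloromethyl carbon instead of ortho to the hydroxyl. The fallback sets the position by symmetry and not by direction. It sets out from 4. NBS in MeCN would brominate one of the two equivalent ring positions to give 1-(3-bromo-2,6-dimethoxy-4-methylphenyl)-2-chloroethan-1-one F7. BCl3 would then cleave the methoxy group that is squeezed between bromine and the acyl group (the more crowded, chelation-assisted one), which returns to the route at 6, cyclised to 7 as in step 3.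

Further compounds
F1 | step 6 | allyl 7-methyl-3-oxooct-6-enoate | C=CCOC(=O)CC(=O)CCC=C(C)C
F2 | step 6 | 3-allyl 1-ethyl 6-(3-bromo-2-hydroxy-6-methoxy-4-methylbenzoyl)-2,4-dihydroxy-5-(3-methylbut-2-en-1-yl)benzene-1,3-dicarboxylate | CCOC(=O)c1c(O)c(C(=O)OCC=C)c(O)c(CC=C(C)C)c1C(=O)c1c(O)c(Br)c(C)cc1OC
F3 | step 6 | 4-(3-bromo-2-hydroxy-6-methoxy-4-methylbenzoyl)-3-(ethoxycarbonyl)-2,6-dihydroxy-5-(3-methylbut-2-en-1-yl)benzoic acid | CCOC(=O)c1c(O)c(C(=O)O)c(O)c(CC=C(C)C)c1C(=O)c1c(O)c(Br)c(C)cc1OC
F4 | step 8 | ethyl 2-[3-bromo-2-(tert-butyldimethylsilyloxy)-6-methoxy-4-methylbenzoyl]-4,6-bis(tert-butyldimethylsilyloxy)-3-(3-methylbut-2-en-1-yl)benzoate | CCOC(=O)c1c(O[Si](C)(C)C(C)(C)C)cc(O[Si](C)(C)C(C)(C)C)c(CC=C(C)C)c1C(=O)c1c(O[Si](C)(C)C(C)(C)C)c(Br)c(C)cc1OC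
F5 | step 8 | (±)-[3-bromo-2-(tert-butyldimethylsilyloxy)-6-methoxy-4-methylphenyl][3,5-bis(tert-butyldimethylsilyloxy)-2-(hydroxymethyl)-6-(3-methylbut-2-en-1-yl)phenyl]methanol | COc1cc(C)c(Br)c(O[Si](C)(C)C(C)(C)C)c1C(O)c1c(CO)c(O[Si](C)(C)C(C)(C)C)cc(O[Si](C)(C)C(C)(C)C)c1CC=C(C)C
F6 | step 8 | 2-[3-bromo-2-(tert-butyldimethylsilyloxy)-6-methoxy-4-methylbenzoyl]-4,6-bis(tert-butyldimethylsilyloxy)-3-(3-methylbut-2-en-1-yl)benzaldehyde | COc1cc(C)c(Br)c(O[Si](C)(C)C(C)(C)C)c1C(=O)c1c(C=O)c(O[Si](C)(C)C(C)(C)C)cc(O[Si](C)(C)C(C)(C)C)c1CC=C(C)C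
F7 | step 3 | 1-(3-bromo-2,6-dimethoxy-4-methylphenyl)-2-chloroethan-1-one | COc1cc(C)c(Br)c(OC)c1C(=O)CCl
A1 | direct plan | methyl 3,5-dihydroxybenzoate | COC(=O)c1cc(O)cc(O)c1
A2 | direct plan | (±)-1-[2-(tert-butyldimethylsilyloxymethyl)-3,5-bis(methoxymethoxy)-6-(3-methylbut-2-en-1-yl)phenyl]-3-methoxyprop-2-yn-1-ol tert-butyldimethylsilyl ether | COC#CC(O[Si](C)(C)C(C)(C)C)c1c(CO[Si](C)(C)C(C)(C)C)c(OCOC)cc(OCOC)c1CC=C(C)C
A3 | direct plan | 3-methylcyclobut-2-en-1-one | CC1=CC(=O)C1
A4 | direct plan | (±)-2-{(tert-butyldimethylsilyloxy)[2-(tert-butyldimethylsilyloxymethyl)-3,5-bis(methoxymethoxy)-6-(3-methylbut-2-en-1-yl)phenyl]methyl}-3-methoxy-5-methylphenol | COc1cc(C)cc(O)c1C(O[Si](C)(C)C(C)(C)C)c1c(CO[Si](C)(C)C(C)(C)C)c(OCOC)cc(OCOC)c1CC=C(C)C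
A5 | direct plan | (±)-[3-bromo-6-methoxy-2-(methoxymethoxy)-4-methylphenyl][2-(hydroxymethyl)-3,5-bis(methoxymethoxy)-6-(3-methylbut-2-en-1-yl)phenyl]methanol | COc1cc(C)c(Br)c(OCOC)c1C(O)c1c(CO)c(OCOC)cc(OCOC)c1CC=C(C)C
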